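**Retrosynthetic overview**

- Endgame: C18 ester and C1 acetate by acylation; diene by two Wittig reactions on a C12 aldehyde; C1–O and C12 from Baeyer–Villiger cleavage of a cyclopentanone bridging C9 and C1; C10 methyl by hydroxyl-directed cyclopropanation and reductive opening.
- Key disconnection: ring B (C5–C10), the C8 carbinol and C9 come from the five-membered ring (C10, C5, C6, C7, C8) of a tricyclic dienone by a type A photorearrangement in aqueous acid; C5 is then corrected by thermodynamic epimerisation through the dienolate.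
- Enabling feature: the cross-conjugated cyclohexadienone C8–C9=C11–C12(=O)–C1=C10, whose only sp3 member C8 carries the methyl group and is shared with the cyclopentane C8–C7–C6–C5–C10, and whose C1 is alkylated by ring A.
- The dienone comes from alkylative dearomatisation of a para-methylphenol built on a tetralin; C4 and C5 are set on a δ-lactone by rhodium-catalysed asymmetric conjugate addition and two enolate alkylations.
- Ring order: temporary δ-lactone, ring A (Friedel–Crafts), cyclopentane (dearomatisation), cyclopentenone plus ring B (photochemical step), cyclopentenone opened (Baeyer–Villiger, aminolysis).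

Key step: step 10

Remark: labdane numbering (C1–C20; C17 on C8, C18 the oxygenated carbon on C4, C20 on C10) and α/β descriptors relative to the β C10 methyl are used for all intermediates; the sense of induction of (R)-binap in step 1 is assigned by analogy with cyclic enones.

**Step 1**
Reactants: 1 5,6-dihydro-2H-pyran-2-one; 2 (5-methoxy-2-methylphenyl)boronic acid
Product: 3 (4R)-4-(5-methoxy-2-methylphenyl)oxan-2-one
Conditions: [Rh(OH)((R)-binap)]2 (2.5 mol %), 2 (2.5 equiv), 1,4-dioxane/H2O 10:1, 40 °C
Reagents that add atoms: (5-methoxy-2-methylphenyl)boronic acid 2, COc1ccc(C)c(c1)B(O)O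
Why: Hayashi–Miyaura asymmetric 1,4-addition of an arylboronic acid to an unsaturated δ-lactone; the binap–rhodium aryl species selects one enantioface of the enoate and sets the future C5.

**Step 2**
Reactants: 3 aryl lactone; 4 allyl bromide
Product: 6 (3S,4R)-3-allyl-4-(5-methoxy-2-methylphenyl)oxan-2-one, via lithium enolate 5 (not isolated)
Conditions: LiN(iPr)2, THF, −78 °C; then 4, −78 → −40 °C
Reagents that add atoms: allyl bromide 4, C=CCBr
Why: Lactone enolate alkylation anti to the neighbouring aryl group (trans product); this centre is enolised again in step 3, so only the constitution matters here.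

**Step 3**
Reactants: 6 allyl lactone; 7 iodomethane
Product: 9 (3R,4S)-3-allyl-4-(5-methoxy-2-methylphenyl)-3-methyloxan-2-one, via lithium enolate 8 (not isolated)
Conditions: LiN(iPr)2, THF/DMPU, −78 °C; then 7, −78 → 0 °C
Reagents that add atoms: iodomethane 7, CI
Why: Second enolate alkylation; methyl iodide enters anti to the aryl group and creates quaternary C4 with methyl trans and allyl cis to the aryl ring.

**Step 4**
Reactants: 9 allyl methyl lactone
Product: 10 2-[(3R,4S)-4-(5-methoxy-2-methylphenyl)-3-methyl-2-oxooxan-3-yl]acetaldehyde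
Conditions: OsO4 (2 mol %), NaIO4 (4 equiv), 2,6-lutidine, 1,4-dioxane/H2O 3:1, rt
Reagents that add atoms: sodium periodate, [Na+].[O-]I(=O)(=O)=O
Why: Lemieux–Johnson cleavage of the terminal alkene (dihydroxylation, glycol cleavage) gives the C2 aldehyde without touching a stereocentre.

**Step 5**
Reactants: 10 lactone aldehyde
Product: 12 tricyclic lactone (12-methoxy-8-methyl arene, ring A closed, δ-lactone C18(=O)–O–C7 cis-fused on the α face at C4–C5, 4β-methyl, 5β-H), via benzylic carbinol 11 (not isolated)
Conditions: Et3SiH (3 equiv), CF3CO2H/CH2Cl2 1:1, 0 °C → rt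
Reagents that add atoms: none
Why: Intramolecular Friedel–Crafts hydroxyalkylation at the only free ortho position of the arene (ortho to OMe), then ionic hydrogenation of the electron-rich benzylic carbinol; C4 and C5 are untouched.

**Step 6**
Reactants: 12 tricyclic lactone
Product: 13 bromo acid phenol (12-hydroxy arene, 4α-CO2H, 4β-CH3, 5α-(2-bromoethyl), 5β-H)
Conditions: BBr3 (4 equiv), CH2Cl2, −78 °C → rt; H2O
Reagents that add atoms: boron tribromide, BrB(Br)Br
Why: BBr3 cleaves the aryl methyl ether and opens the δ-lactone by bromide attack at the primary O–CH2 carbon C7, unveiling phenol, C7 bromide and C18 acid in one operation.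

**Step 7**
Reactants: 13 bromo acid phenol
Product: 14 bromo alcohol phenol (C18 CH2OH)
Conditions: BH3·THF (4 equiv), THF, 0 °C → rt; MeOH
Reagents that add atoms: none
Why: Chemoselective borane reduction of the carboxylic acid in the presence of the primary bromide.

**Step 8**
Reactants: 14 bromo alcohol phenol
Product: 15 bis(triisopropylsilyl) ether (aryl O–Si and C18 O–Si)
Conditions: iPr3SiOTf (2.5 equiv), 2,6-lutidine (4 equiv), CH2Cl2, 0 °C
Reagents that add atoms: triisopropylsilyl trifluoromethanesulfonate, CC(C)[Si](OS(=O)(=O)C(F)(F)F)(C(C)C)C(C)C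
Why: Exhaustive silylation protects the neopentyl alcohol for the rest of the route and masks the phenol, so that only the phenoxide is nucleophilic in step 9.

**Step 9**
Reactants: 15 bis-silyl ether
Product: 17 (4R,5S,8S)-tricyclic dienone (C9=C11–C12(=O)–C1=C10, C8 quaternary with CH3, cyclopentane C10–C5–C6–C7–C8, 5β-H, C18 OSi(iPr)3), via tetrabutylammonium phenoxide 16 (not isolated)
Conditions: Bu4NF (1.0 equiv), THF, 0 °C, 15 min; then 0.005 M, 65 °C
Reagents that add atoms: none
Why: One equivalent of fluoride cleaves only the aryl silyl ether, and the phenoxide undergoes intramolecular para-C-alkylation by the C7 bromide (alkylative dearomatisation); O-alkylation and ortho attack are geometrically excluded, and because the tether hangs from C5 the C7–C8 bond forms on the face carrying C6, which places the C8 methyl cis to H5.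

**Step 10**
Reactants: 17 tricyclic dienone
Product: 19 (5S,8R,9R)-hydroxy enone (ring B six-membered, 8α-OH, 8β-CH3, 9α-H, C12 ketone, C1=C10, 5β-H), via oxyallyl zwitterion 18 (not isolated)
Conditions: hν (medium-pressure Hg lamp, Pyrex, λ > 300 nm), AcOH/H2O/1,4-dioxane 5:4:2, N2, 15 °C, to about 80% conversion
Reagents that add atoms: water, O
Why: Excitation of the cross-conjugated dienone leads to β,β′-bonding between C9 and C10 and to the bicyclo[3.1.0] oxyallyl zwitterion 18, which is protonated on oxygen; the resulting cyclopropylcarbinyl cation (charge on C1) opens by cleavage of C8–C10 while water binds at C8. The closest known reactions are the santonin → isophotosantonic lactone rearrangement and its counterpart in bicyclic 6/5-fused 4-alkylcyclohexadienones, which give 5/6-fused γ-hydroxy enones (type A dienone photorearrangement in protic acid). The cyclopentenone ring (C9, C11, C12, C1, C10) is closed by the C9–C10 bond as a three-membered β,β′ closure inside the dienone, and ring B is not closed anew but results from the cyclopentane C10–C5–C6–C7–C8 by insertion of C9 between C8 and C10 (cyclopropylcarbinyl to homoallyl opening). C9 is set by the geometry of 18, since the cyclopentane must stay cis-fused on the cyclopropane, so C8 tilts toward its methyl face and H9 ends anti to the C8 methyl; C8 is set by backside attack of water on the breaking C8–C10 bond (inversion, 8S dienone to 8R carbinol with equatorial OH). The step needs cleavage of C8–C10 and not of C8–C9 (spiro ketone) and capture before the 1,4-shift to a lumiketone: the alkyl substituent on C1 (ring A) stabilises positive charge next to C10, the protic medium intercepts 18, and irradiation through Pyrex to partial conversion limits secondary photolysis of the cyclopentenone. C5 is not touched, so 19 is formed as the strained 5β-H epimer that step 11 corrects.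

**Step 11**
Reactants: 19 hydroxy enone (5β-H)
Product: 21 (5R,8R,9R)-hydroxy enone (5α-H), via extended dienolate 20 (not isolated)
Conditions: DBU (0.5 equiv), toluene, 60 °C
Reagents that add atoms: none
Why: Vinylogous epimerisation: γ-deprotonation at C5 gives the extended dienolate and thermodynamic reprotonation funnels C5 to the α-H epimer, the only one in which ring B is a chair with C4 equatorial while C11 stays coplanar with the cyclopentenone.

**Step 12**
Reactants: 21 hydroxy enone (5α-H)
Product: 22 (12S)-allylic alcohol (12β-OH)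
Conditions: (R)-2-methyl-CBS-oxazaborolidine (0.3 equiv), BH3·SMe2 (1.5 equiv), THF, −30 °C
Reagents that add atoms: none
Why: Corey–Bakshi–Shibata 1,2-reduction; with the alkenyl side (C1) as the large group the (R)-catalyst delivers hydride to the α face of C12 and gives the 12β-alcohol.

**Step 13**
Reactants: 22 allylic alcohol; 23 diiodomethane
Product: 24 cyclopropyl carbinol (CH2 bridging C1 and C10 on the β face)
Conditions: Et2Zn (5 equiv), CH2I2 (10 equiv), CH2Cl2, 0 °C → rt
Reagents that add atoms: diiodomethane 23, ICI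
Why: Hydroxyl-directed Simmons–Smith (Furukawa) cyclopropanation; the zinc alkoxide of the 12β-OH delivers CH2 to the β face of the tetrasubstituted C1=C10 bond, syn to the C8 methyl.

**Step 14**
Reactants: 24 cyclopropyl carbinol
Product: 25 cyclopropyl ketone
Conditions: Dess–Martin periodinane (1.5 equiv), NaHCO3, CH2Cl2, rt
Reagents that add atoms: none
Why: Dess–Martin oxidation of the secondary carbinol; the tertiary C8 alcohol is inert.

**Step 15**
Reactants: 25 cyclopropyl ketone
Product: 27 tricyclic ketone (10β-CH3, 1α-H, cyclopentanone C9–C11–C12(=O)–C1–C10), via lithium enolate 26 (not isolated)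
Conditions: Li (4 equiv), NH3(l)/THF, −78 °C, 20 min; solid NH4Cl
Reagents that add atoms: none
Why: Dissolving-metal cleavage of the conjugated cyclopropyl ketone breaks the bond that overlaps with the carbonyl π system (C1–C20, not the in-plane C1–C10) and gives the C10 methyl; the enolate is protonated at C1 from the α face, anti to that methyl.

**Step 16**
Reactants: 27 tricyclic ketone
Product: 28 δ-lactone (C12(=O)–O–C1, oxygen on the β face of C1)
Conditions: mCPBA (2 equiv), NaHCO3, CH2Cl2, rt
Reagents that add atoms: 3-chloroperoxybenzoic acid, O=C(OO)c1cccc(Cl)c1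
Why: Baeyer–Villiger oxidation; secondary C1 migrates in preference to primary C11 with retention, which installs the 1β oxygen.

**Step 17**
Reactants: 28 δ-lactone
Product: 29 dihydroxy Weinreb amide (1β-OH, 8α-OH, C12 amide)
Conditions: MeONHMe·HCl (5 equiv), Me3Al (5 equiv), CH2Cl2, 0 °C → rt; Rochelle salt
Reagents that add atoms: N,O-dimethylhydroxylamine hydrochloride, CNOC.Cl
Why: Weinreb aminolysis of the lactone by the aluminium amide frees the 1β-hydroxyl; a translactonised 8,12-lactone would open to the same amide.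

**Step 18**
Reactants: 29 dihydroxy amide; 30 acetic anhydride
Product: 31 1β-acetoxy Weinreb amide
Conditions: Ac2O (3 equiv), pyridine, DMAP (0.1 equiv), 0 °C → rt
Reagents that add atoms: acetic anhydride 30, CC(=O)OC(C)=O
Why: Acylation of the secondary 1β-OH; the tertiary C8 alcohol does not react under these conditions.

**Step 19**
Reactants: 31 acetoxy amide
Product: 32 C12 aldehyde (in equilibrium with its 8,12-hemiacetal)
Conditions: Cp2Zr(H)Cl (3 equiv), THF, rt, 30 min; aq. NaHCO3
Reagents that add atoms: none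
Why: Reduction of the Weinreb amide with Cp2Zr(H)Cl (Schwartz reagent) stops at the aldehyde and leaves the acetate intact.

**Step 20**
Reactants: 32 aldehyde; 33 2-(triphenylphosphoranylidene)propanal
Product: 34 (12E)-enal (C12=C13(CH3)–CHO)
Conditions: 33 (3 equiv), toluene, 90 °C
Reagents that add atoms: 2-(triphenylphosphoranylidene)propanal 33, CC(C=O)=P(c1ccccc1)(c1ccccc1)c1ccccc1
Why: Wittig olefination with a stabilised ylide, which gives the E trisubstituted enal under thermodynamic control.

**Step 21**
Reactants: 34 enal; 35 methyltriphenylphosphonium bromide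
Product: 36 (12E)-diene silyl ether
Conditions: 35 (2.5 equiv), KN(SiMe3)2 (2.4 equiv), THF, 0 °C; then 34, −78 → 0 °C
Reagents that add atoms: methyltriphenylphosphonium bromide 35, C[P+](c1ccccc1)(c1ccccc1)c1ccccc1.[Br-]
Why: Wittig methylenation of the enal completes the (E)-3-methylpenta-2,4-dienyl chain without affecting the 12E geometry.

**Step 22**
Reactants: 36 diene silyl ether
Product: 37 C18 alcohol (1β-acetoxy-labda-12E,14-diene-8α,18-diol)
Conditions: HF·pyridine, pyridine/THF, 0 °C → rt
Reagents that add atoms: none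
Why: Buffered fluoride desilylation of the primary silyl ether spares the acetate, the diene and the tertiary alcohol.

**Step 23**
Reactants: 37 C18 alcohol; 38 icosanoyl chloride
Product: 39 1β-acetoxy-8α-hydroxylabda-12E,14-dien-18-yl icosanoate (target)
Conditions: 38 (1.3 equiv), pyridine, DMAP (0.1 equiv), CH2Cl2, 0 °C → rt
Reagents that add atoms: icosanoyl chloride 38, CCCCCCCCCCCCCCCCCCCC(Cl)=O
Why: Acylation of the primary C18 hydroxyl; the tertiary C8 alcohol is unreactive.

**Compound list**

1 | 5,6-dihydro-2H-pyran-2-one | O=C1C=CCCO1 | starting material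
2 | (5-methoxy-2-methylphenyl)boronic acid | COc1ccc(C)c(c1)B(O)O | starting material
3 | (4R)-4-(5-methoxy-2-methylphenyl)oxan-2-one | COc1ccc(C)c(c1)[C@@H]1CCOC(=O)C1 | intermediate
4 | allyl bromide | C=CCBr | starting material
5 | lithium enolate of 3 (not isolated) | COc1ccc(C)c(c1)[C@@H]1CCOC([O-])=C1.[Li+] | intermediate
6 | (3S,4R)-3-allyl-4-(5-methoxy-2-methylphenyl)oxan-2-one | COc1ccc(C)c(c1)[C@@H]1CCOC(=O)[C@H]1CC=C | intermediate
7 | iodomethane | CI | starting material
8 | lithium enolate of 6 (not isolated) | COc1ccc(C)c(c1)[C@@H]1CCOC([O-])=C1CC=C.[Li+] | intermediate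
9 | (3R,4S)-3-allyl-4-(5-methoxy-2-methylphenyl)-3-methyloxan-2-one | COc1ccc(C)c(c1)[C@@H]1CCOC(=O)[C@]1(C)CC=C | intermediate
10 | 2-[(3R,4S)-4-(5-methoxy-2-methylphenyl)-3-methyl-2-oxooxan-3-yl]acetaldehyde | COc1ccc(C)c(c1)[C@@H]1CCOC(=O)[C@]1(C)CC=O | intermediate
11 | benzylic carbinol, C2 epimers (not isolated) | COc1ccc(C)c2c1C(O)C[C@@]3(C)C(=O)OCC[C@@H]23 | intermediate
12 | tricyclic lactone (methoxy arene, ring A, cis-fused δ-lactone) | COc1ccc(C)c2c1CC[C@@]3(C)C(=O)OCC[C@@H]23 | intermediate
13 | bromo acid phenol | Oc1ccc(C)c2c1CC[C@@](C)(C(O)=O)[C@H]2CCBr | intermediate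
14 | bromo alcohol phenol | Oc1ccc(C)c2c1CC[C@@](C)(CO)[C@H]2CCBr | intermediate
15 | bis(triisopropylsilyl) ether | CC(C)[Si](Oc1ccc(C)c2c1CC[C@@](C)(CO[Si](C(C)C)(C(C)C)C(C)C)[C@H]2CCBr)(C(C)C)C(C)C | intermediate
16 | tetrabutylammonium phenoxide (not isolated) | CCCC[N+](CCCC)(CCCC)CCCC.[O-]c1ccc(C)c2c1CC[C@@](C)(CO[Si](C(C)C)(C(C)C)C(C)C)[C@H]2CCBr | intermediate
17 | (4R,5S,8S)-tricyclic dienone | O=C1C=C[C@]2(C)CC[C@H]3C2=C1CC[C@@]3(C)CO[Si](C(C)C)(C(C)C)C(C)C | intermediate
18 | oxyallyl zwitterion (not isolated) | [O-]C1=C[C@H]2[C@]3(C)CC[C@H]4[C@]23[C+]1CC[C@@]4(C)CO[Si](C(C)C)(C(C)C)C(C)C | intermediate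
19 | hydroxy enone, 5β-H | O=C1C[C@@H]2C3=C1CC[C@@](C)(CO[Si](C(C)C)(C(C)C)C(C)C)[C@H]3CC[C@@]2(C)O | intermediate
20 | extended dienolate, DBU-H salt (not isolated) | [O-]C1=C2CC[C@@](C)(CO[Si](C(C)C)(C(C)C)C(C)C)C3=C2[C@@H](C1)[C@](C)(O)CC3.C1CCC2=[NH+]CCCN2CC1 | intermediate
21 | hydroxy enone, 5α-H | O=C1C[C@@H]2C3=C1CC[C@@](C)(CO[Si](C(C)C)(C(C)C)C(C)C)[C@@H]3CC[C@@]2(C)O | intermediate
22 | (12S)-allylic alcohol, 12β-OH | O[C@H]1C[C@@H]2C3=C1CC[C@@](C)(CO[Si](C(C)C)(C(C)C)C(C)C)[C@@H]3CC[C@@]2(C)O | intermediate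
23 | diiodomethane | ICI | starting material
24 | cyclopropyl carbinol | O[C@H]1C[C@@H]2[C@@]34C[C@@]13CC[C@@](C)(CO[Si](C(C)C)(C(C)C)C(C)C)[C@@H]4CC[C@@]2(C)O | intermediate
25 | cyclopropyl ketone | O=C1C[C@@H]2[C@@]34C[C@@]13CC[C@@](C)(CO[Si](C(C)C)(C(C)C)C(C)C)[C@@H]4CC[C@@]2(C)O | intermediate
26 | lithium enolate (not isolated) | [Li+].[O-]C1=C2CC[C@@](C)(CO[Si](C(C)C)(C(C)C)C(C)C)[C@@H]3CC[C@@](C)(O)[C@H](C1)[C@@]23C | intermediate
27 | tricyclic ketone with 10β-methyl | O=C1C[C@@H]2[C@@]3(C)[C@H]1CC[C@@](C)(CO[Si](C(C)C)(C(C)C)C(C)C)[C@@H]3CC[C@@]2(C)O | intermediate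
28 | δ-lactone (C12(=O)–O–C1) | O=C1C[C@@H]2[C@@]3(C)[C@H](O1)CC[C@@](C)(CO[Si](C(C)C)(C(C)C)C(C)C)[C@@H]3CC[C@@]2(C)O | intermediate
29 | dihydroxy Weinreb amide | CON(C)C(=O)C[C@@H]1[C@@]2(C)[C@H](O)CC[C@@](C)(CO[Si](C(C)C)(C(C)C)C(C)C)[C@@H]2CC[C@@]1(C)O | intermediate
30 | acetic anhydride | CC(=O)OC(C)=O | starting material
31 | 1β-acetoxy Weinreb amide | CON(C)C(=O)C[C@@H]1[C@@]2(C)[C@H](OC(C)=O)CC[C@@](C)(CO[Si](C(C)C)(C(C)C)C(C)C)[C@@H]2CC[C@@]1(C)O | intermediate
32 | C12 aldehyde | O=CC[C@@H]1[C@@]2(C)[C@H](OC(C)=O)CC[C@@](C)(CO[Si](C(C)C)(C(C)C)C(C)C)[C@@H]2CC[C@@]1(C)O | intermediate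
33 | 2-(triphenylphosphoranylidene)propanal | CC(C=O)=P(c1ccccc1)(c1ccccc1)c1ccccc1 | starting material
34 | (12E)-enal | O=C/C(C)=C/C[C@@H]1[C@@]2(C)[C@H](OC(C)=O)CC[C@@](C)(CO[Si](C(C)C)(C(C)C)C(C)C)[C@@H]2CC[C@@]1(C)O | intermediate
35 | methyltriphenylphosphonium bromide | C[P+](c1ccccc1)(c1ccccc1)c1ccccc1.[Br-] | starting material
36 | (12E)-diene silyl ether | C=C/C(C)=C/C[C@@H]1[C@@]2(C)[C@H](OC(C)=O)CC[C@@](C)(CO[Si](C(C)C)(C(C)C)C(C)C)[C@@H]2CC[C@@]1(C)O | intermediate
37 | 1β-acetoxylabda-12E,14-diene-8α,18-diol | C=C/C(C)=C/C[C@@H]1[C@@]2(C)[C@H](OC(C)=O)CC[C@@](C)(CO)[C@@H]2CC[C@@]1(C)O | intermediate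
38 | icosanoyl chloride | CCCCCCCCCCCCCCCCCCCC(Cl)=O | starting material
39 | 1β-acetoxy-8α-hydroxylabda-12E,14-dien-18-yl icosanoate | C=C/C(C)=C/C[C@@H]1[C@@]2(C)[C@H](OC(C)=O)CC[C@@](C)(COC(=O)CCCCCCCCCCCCCCCCCCC)[C@@H]2CC[C@@]1(C)O | target

**Summary**

Total step count: 23. Longest linear sequence: 23 steps (from 1 and 2).

**Steps most likely to fail**

Step 9. The two-carbon tether may not reach the π face of C8: the closure is five-membered with both C8 and C10 of the phenoxide inside the new ring, a stereoelectronically disfavoured alkylation geometry, so intermolecular O-alkylation or loss of the bromide can take over. Fallback: close the cyclopentane on a non-aromatic enolate in which C10 is sp3, setting out from 12 and coming back at 17. LiAlH4 reduces 12 to anisole diol F1. Birch reduction (Li, NH3, EtOH) and acid hydrolysis give cyclohexenone diol F2, whose double-bond isomers converge on hydrogenation (H2, Pd/C) to cyclohexanone diol F3. Tosylation of the unhindered C7 hydroxyl gives monotosylate F4 and iPr3SiOTf/2,6-lutidine gives silyl ether F5. LiN(iPr)2/Me3SiCl followed by Pd(OAc)2 (Saegusa–Ito oxidation through the less substituted enolate) gives C9=C11 enone F6. KOtBu in t-BuOH then closes the ring by γ-alkylation of the extended dienolate at C8 (five-membered closure with the enolate outside the new ring) to tricyclic enone F7, and DDQ dehydrogenation across C1–C10 returns to 17.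

Step 10. The cyclopropane of 18 may open toward the spiro ketone (cleavage of C8–C9), or the cyclopentenone product may be consumed by secondary photolysis before conversion is useful. Fallback: carry out the same shift of C10 from C8 to C9 thermally through radicals, setting out from 17 and coming back at 19. HBr in AcOH adds to the less substituted C9=C11 enone to give β-bromo ketone F8. Bu3SnH with Et3B under a slow bleed of air generates the C9 radical, which closes onto C10 and reopens by cleavage of C8–C10 (radical 1,2-alkenyl shift, a Dowd–Beckwith-type ring expansion) to the tertiary C8 radical; oxygen trapping gives hydroperoxide F9, and PPh3 reduces it to 19. C8 epimers, if both form, are separated there.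

Step 13. The zinc carbenoid may not be delivered to the tetrasubstituted ring-fusion alkene next to the axial C8 methyl (no conversion, or attack from the α face). Fallback: transfer the carbon from the same 12β oxygen by a sigmatropic shift, setting out from 22 and coming back at 27. KH and Bu3SnCH2I give stannylmethyl ether F10. n-BuLi triggers the Still–Wittig [2,3] rearrangement, which places CH2OH suprafacially on the β face of C10 and moves the double bond to C1=C12 (hydroxymethyl alkene F11). I2/PPh3/imidazole gives neopentyl iodide F12 and Bu3SnH/AIBN gives methyl alkene F13. Hydroboration–oxidation puts H on C1 from the α face and OH on C12 (alcohol F14), and Dess–Martin oxidation returns to 27.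

**Further compounds**

F1 | step 9 | anisole diol | COc1ccc(C)c2c1CC[C@@](C)(CO)[C@H]2CCO
F2 | step 9 | cyclohexenone diol (double-bond isomers, C8 unassigned) | O=C1CCC(C)C2=C1CC[C@@](C)(CO)[C@H]2CCO
F3 | step 9 | cyclohexanone diol (C1, C8, C10 unassigned) | O=C1CCC(C)C2C1CC[C@@](C)(CO)[C@H]2CCO
F4 | step 9 | C7 monotosylate | O=C1CCC(C)C2C1CC[C@@](C)(CO)[C@H]2CCOS(=O)(=O)c3ccc(C)cc3
F5 | step 9 | C18 silyl ether tosylate | O=C1CCC(C)C2C1CC[C@@](C)(CO[Si](C(C)C)(C(C)C)C(C)C)[C@H]2CCOS(=O)(=O)c3ccc(C)cc3
F6 | step 9 | C9=C11 enone tosylate | O=C1C=CC(C)C2C1CC[C@@](C)(CO[Si](C(C)C)(C(C)C)C(C)C)[C@H]2CCOS(=O)(=O)c3ccc(C)cc3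
F7 | step 9 | tricyclic enone (C1, C10 unassigned) | O=C1C=C[C@]2(C)CC[C@H]3C2C1CC[C@@]3(C)CO[Si](C(C)C)(C(C)C)C(C)C
F8 | step 10 | β-bromo ketone (C9 unassigned) | O=C1CC(Br)[C@]2(C)CC[C@H]3C2=C1CC[C@@]3(C)CO[Si](C(C)C)(C(C)C)C(C)C
F9 | step 10 | C8 hydroperoxide | O=C1C[C@@H]2C3=C1CC[C@@](C)(CO[Si](C(C)C)(C(C)C)C(C)C)[C@H]3CC[C@@]2(C)OO
F10 | step 13 | stannylmethyl ether | CCCC[Sn](CCCC)(CCCC)CO[C@H]1C[C@@H]2C3=C1CC[C@@](C)(CO[Si](C(C)C)(C(C)C)C(C)C)[C@@H]3CC[C@@]2(C)O
F11 | step 13 | hydroxymethyl alkene | C1=C2CC[C@@](C)(CO[Si](C(C)C)(C(C)C)C(C)C)[C@@H]3CC[C@@](C)(O)[C@H](C1)[C@@]23CO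
F12 | step 13 | neopentyl iodide | C1=C2CC[C@@](C)(CO[Si](C(C)C)(C(C)C)C(C)C)[C@@H]3CC[C@@](C)(O)[C@H](C1)[C@@]23CI
F13 | step 13 | methyl alkene | C1=C2CC[C@@](C)(CO[Si](C(C)C)(C(C)C)C(C)C)[C@@H]3CC[C@@](C)(O)[C@H](C1)[C@@]23C
F14 | step 13 | C12 alcohol (C12 unassigned) | OC1C[C@@H]2[C@@]3(C)[C@H]1CC[C@@](C)(CO[Si](C(C)C)(C(C)C)C(C)C)[C@@H]3CC[C@@]2(C)O
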